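**Plan**

- Retrosynthesis: cut C3–Br first (electrophilic bromination of the pyrrole ring), then N1–C2 (vinyl C–N coupling), then C2=C3 (dibromo-olefination of an aldehyde whose carbon becomes C3). The amine is traced back to a nitro group.
- Enabling feature: C2 holds both a bromine and the bond to N1. It therefore corresponds to the CBr2 terminus of a 1,1-dibromoalkene that trades one bromine for nitrogen. The C7 bromine sits on the benzene ring next to C7a–N1 and is bought with the arene.
- Forward: the benzene ring arrives with Br, N and the future C3 carbon on three neighbouring positions. C2 is added as a one-carbon unit, the nitro group is reduced, the pyrrole ring (the only ring formed) is closed, and C3–Br is installed last.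
- Stereochemistry: the target is flat and achiral, so no stereocentre has to be set. The one geometric question, which of the two vinyl bromines is displaced, is settled by the ring being formed.

Key step: step 3

Assumption: 3-bromo-2-nitrobenzaldehyde is taken as a catalogue chemical, and the N–H 2-bromoindole stage is treated as light-, acid- and air-sensitive and carried on without storage.

**Step 1**
Reactants: 1 3-bromo-2-nitrobenzaldehyde; 2 carbon tetrabromide
Product: 4 1-bromo-3-(2,2-dibromovinyl)-2-nitrobenzene, via (dibromomethylene)triphenylphosphorane 3 (not isolated)
Conditions: PPh3 (4 equiv), CBr4 (2 equiv), CH2Cl2, 0 °C to rt; hexane, filtration through silica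
Reagents that add atoms: carbon tetrabromide 2, BrC(Br)(Br)Br
Why: In this Ramirez dibromo-olefination (first stage of the Corey–Fuchs sequence), ylide 3, formed from PPh3 and 2, undergoes a Wittig reaction with the electron-poor aldehyde, while the nitro group and the aryl bromide are inert to PPh3/CBr4 at this temperature.

**Step 2**
Reactants: 4 1-bromo-3-(2,2-dibromovinyl)-2-nitrobenzene
Product: 5 2-bromo-6-(2,2-dibromovinyl)aniline
Conditions: SnCl2·2H2O (5 equiv), EtOH, reflux; aq. K2CO3, Celite
Reagents that add atoms: none
Why: Chemoselective nitro reduction by divalent tin (SnCl2 reduction) proceeds by stepwise electron transfer and protonation at nitrogen and should leave the aryl C–Br bond, both vinyl C–Br bonds and the alkene untouched, as is routine for ortho-nitro-β,β-dibromostyrenes.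

**Step 3**
Reactants: 5 2-bromo-6-(2,2-dibromovinyl)aniline
Product: 6 2,7-dibromo-1H-indole
Conditions: Pd(OAc)2 (5 mol%), P(t-Bu)3 (10 mol%), K2CO3 (2 equiv), toluene (0.1 M), 100 °C, Ar; short silica plug, used at once
Reagents that add atoms: none
Why: Zerovalent palladium carrying P(t-Bu)3 (formed in the flask from Pd(OAc)2 and the phosphine) inserts into the vinyl C–Br bond that lies cis to the arene, the ortho NH2 binds to the divalent palladium centre and is deprotonated by K2CO3 to give a six-membered azapalladacycle, and C–N reductive elimination forms N1–C2 and returns the catalyst. The closest known reaction type is this very one, the intramolecular Buchwald–Hartwig-type vinyl amination of ortho-(2,2-dibromovinyl)anilines to 2-bromoindoles. The pyrrole ring closes in a formal 5-endo-trig mode, both alkene carbons (C2 and C3) ending inside the ring, and the usual stereoelectronic penalty for such closures does not apply because the bond comes from reductive elimination at the metal and not from attack on the π bond. No stereocentre is created; the only geometric question is which vinyl bromine leaves, and the tether answers it, since nitrogen can reach only the position cis to the arene and the trans bromine therefore ends up on C2. The step needs chemoselectivity among four C–Br bonds (cis vinyl, trans vinyl, aryl C7 and the C2–Br of 6): insertion at the three unwanted sites finds no nucleophile within reach and, with the very bulky phosphine, is undone by C–Br reductive elimination, so the material should drain through the one intramolecular channel. The weak, poorly soluble base, moderate dilution and the low nucleophilicity of an aniline flanked by bromine and the vinyl group hold back intermolecular N-arylation.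

**Step 4**
Reactants: 6 2,7-dibromo-1H-indole; 7 N-bromosuccinimide
Product: 8 2,3,7-tribromo-1H-indole
Conditions: NBS (1.0 equiv), anhydrous DMF, 0 °C, dark; aq. Na2S2O3/NaHCO3
Reagents that add atoms: N-bromosuccinimide 7, O=C1CCC(=O)N1Br
Why: Electrophilic aromatic substitution takes place at C3, the only free position of the pyrrole ring and the enamine-like β-carbon, so one equivalent of NBS in the cold should react there well before the bromine-deactivated benzene ring does.

**Compound list**

1 | 3-bromo-2-nitrobenzaldehyde | O=Cc1cccc(Br)c1[N+](=O)[O-] | starting material
2 | carbon tetrabromide | BrC(Br)(Br)Br | starting material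
3 | (dibromomethylene)triphenylphosphorane | BrC(Br)=P(c1ccccc1)(c1ccccc1)c1ccccc1 | intermediate
4 | 1-bromo-3-(2,2-dibromovinyl)-2-nitrobenzene | O=[N+]([O-])c1c(Br)cccc1C=C(Br)Br | intermediate
5 | 2-bromo-6-(2,2-dibromovinyl)aniline | Nc1c(Br)cccc1C=C(Br)Br | intermediate
6 | 2,7-dibromo-1H-indole | Brc1cc2cccc(Br)c2[nH]1 | intermediate
7 | N-bromosuccinimide | O=C1CCC(=O)N1Br | starting material
8 | 2,3,7-tribromo-1H-indole | Brc1[nH]c2c(Br)cccc2c1Br | target

Total step count: 4
Longest linear sequence: 4 steps (1 → 4 → 5 → 6 → 8)

**Steps most likely to fail**

**Step 3.**
- Risk: palladium insertion into the aryl C7–Br bond or into the C2–Br bond of the product may turn productive, leading to intermolecular N-arylation, oligomerisation or hydrodebromination. The hindered, weakly basic NH2 may also bind too poorly for the palladacycle to form.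
- Fallback: a metal-free, anionic closure of the same N1–C2 bond, setting out from 5. The aniline is made more acidic by mesylation (MsCl, pyridine, CH2Cl2) to give N-[2-bromo-6-(2,2-dibromovinyl)phenyl]methanesulfonamide F1. Cs2CO3 in warm DMSO should eliminate HBr to the bromoalkyne N-[2-bromo-6-(bromoethynyl)phenyl]methanesulfonamide F2. Its sulfonamide anion then adds 5-endo-dig to the bromine-bearing alkyne carbon to give 2,7-dibromo-1-(methylsulfonyl)-1H-indole F3. Aqueous NaOH in MeOH/THF cleaves the strained N–S bond, and the sequence comes back to the route at 6.

**Step 4.**
- Risk: the free N–H 2-bromoindole may decompose under the traces of HBr that accompany NBS. It may also undergo oxidative hydrolysis at C2 with adventitious water, or take up a second bromine on the benzene ring.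
- Fallback: bromination of a carbamate-damped indole, setting out from 6. Boc2O with catalytic DMAP in MeCN should give tert-butyl 2,7-dibromo-1H-indole-1-carboxylate F4, which is storable and less oxidisable. NBS in DMF at rt then brominates C3 to give tert-butyl 2,3,7-tribromo-1H-indole-1-carboxylate F5. Catalytic K2CO3 in MeOH removes the crowded, electron-poor carbamate under non-acidic conditions and delivers 8.

**Step 2.**
- Risk: reductive loss of a vinyl bromine, stalling at the hydroxylamine stage, or loss of material in tin-salt emulsions during work-up.
- Fallback: inversion of the order of events so that no vinyl bromide ever meets a reductant, setting out from 1. Iron powder and NH4Cl in aqueous EtOH reduce the nitro group to give 2-amino-3-bromobenzaldehyde F6. Ylide 3 is generated separately from commercial (dibromomethyl)triphenylphosphonium bromide and KOt-Bu in THF, so no dibromotriphenylphosphorane is present to attack the free amine. This ylide olefinates the aldehyde in a Wittig reaction, and the sequence returns to the route at 5.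

**Further compounds**

F1 | step 3 | N-[2-bromo-6-(2,2-dibromovinyl)phenyl]methanesulfonamide | CS(=O)(=O)Nc1c(Br)cccc1C=C(Br)Br
F2 | step 3 | N-[2-bromo-6-(bromoethynyl)phenyl]methanesulfonamide | CS(=O)(=O)Nc1c(Br)cccc1C#CBr
F3 | step 3 | 2,7-dibromo-1-(methylsulfonyl)-1H-indole | CS(=O)(=O)n1c(Br)cc2cccc(Br)c21
F4 | step 4 | tert-butyl 2,7-dibromo-1H-indole-1-carboxylate | CC(C)(C)OC(=O)n1c(Br)cc2cccc(Br)c21
F5 | step 4 | tert-butyl 2,3,7-tribromo-1H-indole-1-carboxylate | CC(C)(C)OC(=O)n1c(Br)c(Br)c2cccc(Br)c21
F6 | step 2 | 2-amino-3-bromobenzaldehyde | Nc1c(Br)cccc1C=O
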